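## Retrosynthetic overview

- The target is reached from a C-3 aldehyde / C-1 pivalate by hydride reduction, then MnO2 oxidation of the only allylic CH2OH.
- Key step: an oxirane-initiated cation–olefin cyclisation forms the cyclohexane (ring B) by attack of a sacrificial cyclohexene (ring A) on C-11. The C-7 cation then opens ring A by Grob fragmentation, giving the C-3 aldehyde and the Z-configured C-7=C-2 alkene in the same operation.
- The cascade substrate comes from Sharpless epoxidation of a (Z)-tetrasubstituted allylic alcohol, assembled by B-alkyl Suzuki coupling of a ring A enol triflate with a dienol.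
- The enol triflate comes from 2-methylcyclohexane-1,3-dione (hydroxymethylation, CBS desymmetrisation). The dienol comes from farnesyl bromide (one-carbon homologation), but-2-yn-1-ol (anti-carbomagnesiation) and vinyl bromide.
- Ring order: ring A is carried in from the dione and destroyed; ring B, the only ring of the target, is formed last (step 11).

Assumption: atom labels follow iridal numbering (C-1 aldehyde carbon, C-2=C-7 exocyclic alkene, C-3 hydroxypropyl terminus, C-6/C-10/C-11 ring stereocentres, C-26 ring CH2OH carbon, C-27 methyl on C-10); "homofarnesyl" means (3E,7E)-4,8,12-trimethyltrideca-3,7,11-trien-1-yl; the target is taken as drawn, (6S,10R,11R), Z at C-2=C-7.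

## Route

Step 1
Reactants: 1 2-methylcyclohexane-1,3-dione
Product: 2 2-(hydroxymethyl)-2-methylcyclohexane-1,3-dione
Conditions: 37% aq. CH2O (3 equiv), Et3N (10 mol %), H2O–THF, 23 °C
Reagents that add atoms: formaldehyde, C=O
Why: Base-catalysed aldol (Tollens-type hydroxymethylation) of the doubly activated methine with formaldehyde; the quaternary aldol cannot dehydrate and no stereocentre is formed.

Step 2
Reactants: 2 2-(hydroxymethyl)-2-methylcyclohexane-1,3-dione
Product: 3 (1-methyl-2,6-dioxocyclohexyl)methyl 2,2-dimethylpropanoate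
Conditions: PivCl, pyridine, DMAP (cat.), CH2Cl2, 0 → 23 °C
Reagents that add atoms: pivaloyl chloride, CC(C)(C)C(Cl)=O
Why: DMAP-catalysed O-acylation; the pivalate makes the C-1 oxygen a non-donating spectator that lasts until the final hydride reduction and blocks retro-aldol loss of formaldehyde.

Step 3
Reactants: 3 (1-methyl-2,6-dioxocyclohexyl)methyl 2,2-dimethylpropanoate
Product: 4 [(1S,2S)-2-hydroxy-1-methyl-6-oxocyclohexyl]methyl 2,2-dimethylpropanoate
Conditions: (R)-2-methyl-CBS-oxazaborolidine (20 mol %), BH3·SMe2 (0.6 equiv), THF, −40 °C; MeOH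
Reagents that add atoms: none
Why: Corey–Bakshi–Shibata reduction used as an enantiotopic-group-selective desymmetrisation: the (R)-catalyst sets the carbinol as S and hydride arrives anti to the bulkier CH2OPiv arm, which fixes the quaternary carbon as S (OH cis to CH2OPiv).

Step 4
Reactants: 4 [(1S,2S)-2-hydroxy-1-methyl-6-oxocyclohexyl]methyl 2,2-dimethylpropanoate
Product: 5 [(1S,2S)-1-methyl-6-oxo-2-(trimethylsilyloxy)cyclohexyl]methyl 2,2-dimethylpropanoate
Conditions: TMSCl, imidazole, CH2Cl2, 0 °C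
Reagents that add atoms: chlorotrimethylsilane, C[Si](C)(C)Cl
Why: Silyl ether formation protects the β-hydroxy ketone against retro-aldol cleavage and O-triflation in the next step; no stereocentre is touched.

Step 5
Reactants: 5 [(1S,2S)-1-methyl-6-oxo-2-(trimethylsilyloxy)cyclohexyl]methyl 2,2-dimethylpropanoate
Product: 6 [(1S,6S)-1-methyl-2-(trifluoromethylsulfonyloxy)-6-(trimethylsilyloxy)cyclohex-2-en-1-yl]methyl 2,2-dimethylpropanoate
Conditions: KN(SiMe3)2, THF, −78 °C; PhNTf2, −78 → 0 °C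
Reagents that add atoms: N-phenylbis(trifluoromethanesulfonimide), FC(F)(F)S(=O)(=O)N(c1ccccc1)S(=O)(=O)C(F)(F)F
Why: Regiospecific enolisation (only C-6 carries α-hydrogens) and O-sulfonylation of the enolate give the enol triflate that places the future ring A alkene at C-6=C-7.

Step 6
Reactants: 7 (2E,6E)-1-bromo-3,7,11-trimethyldodeca-2,6,10-triene (farnesyl bromide)
Product: 9 (3E,7E)-4,8,12-trimethyltrideca-3,7,11-trien-1-ol (homofarnesol), via homofarnesyl(isopropoxy)dimethylsilane 8 (not isolated)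
Conditions: ClMgCH2SiMe2(OiPr), Li2CuCl4 (3 mol %), THF, 0 °C; then 30% H2O2, KF, KHCO3, MeOH–THF, 23 °C
Reagents that add atoms: [(isopropoxydimethylsilyl)methyl]magnesium chloride, CC(C)O[Si](C)(C)C[Mg]Cl; hydrogen peroxide, OO
Why: Copper-catalysed SN2 coupling of the allylic bromide with Tamao's hydroxymethyl-anion equivalent, then Tamao oxidation of the C–Si bond, adds the C-12 carbon with the E,E geometry untouched.

Step 7
Reactants: 9 (3E,7E)-4,8,12-trimethyltrideca-3,7,11-trien-1-ol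
Product: 10 (3E,7E)-1-bromo-4,8,12-trimethyltrideca-3,7,11-triene (homofarnesyl bromide)
Conditions: CBr4, PPh3, CH2Cl2, 0 °C
Reagents that add atoms: carbon tetrabromide, BrC(Br)(Br)Br
Why: Appel bromination (SN2 at a primary carbon) gives the Grignard precursor without touching the alkenes.

Step 8
Reactants: 10 (3E,7E)-1-bromo-4,8,12-trimethyltrideca-3,7,11-triene; 11 but-2-yn-1-ol
Product: 14 (2Z)-3-methyl-2-homofarnesylpenta-2,4-dien-1-ol, via homofarnesylmagnesium bromide 12 (not isolated), via cyclic alkenylmagnesium alkoxide 13 (not isolated)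
Conditions: 10, Mg, THF; 11, iPrMgCl (1.0 equiv), THF, 0 °C; combine, CuI (10 mol %), reflux; then vinyl bromide, Pd(PPh3)4 (5 mol %), 40 °C
Reagents that add atoms: vinyl bromide, C=CBr
Why: Duboudin-type copper-catalysed anti-carbomagnesiation puts the alkyl group on the carbinol-bearing alkyne carbon and magnesium cis to CH2O in a five-membered chelate, and Kumada–Corriu coupling of that alkenylmagnesium with vinyl bromide goes with retention, so the tetrasubstituted alkene forms as the single Z isomer (C-9 cis to C-26).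

Step 9
Reactants: 14 (2Z)-3-methyl-2-homofarnesylpenta-2,4-dien-1-ol; 6 ring A enol triflate
Product: 17 [(1S,6S)-6-hydroxy-2-[(3Z,7E,11E)-4-(hydroxymethyl)-3,8,12,16-tetramethylheptadeca-3,7,11,15-tetraen-1-yl]-1-methylcyclohex-2-en-1-yl]methyl 2,2-dimethylpropanoate, via bis(9-BBN) adduct 15 (not isolated), via C-3 trimethylsilyl ether 16 (not isolated)
Conditions: 14, 9-BBN-H (2.3 equiv), THF, 23 °C; then 6, PdCl2(dppf) (5 mol %), AsPh3, Cs2CO3, DMF–H2O, 23 °C; then 10% aq. citric acid, THF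
Reagents that add atoms: none
Why: Anti-Markovnikov hydroboration of the terminal vinyl group by 9-BBN-H (the tetra- and trisubstituted alkenes are inert) and B-alkyl Suzuki–Miyaura coupling with the enol triflate join C-8 to C-7; mild acid then removes the trimethylsilyl ether.

Step 10
Reactants: 17 coupled allylic alcohol
Product: 18 [(1S,6S)-6-hydroxy-2-{2-[(2R,3S)-3-(hydroxymethyl)-2-methyl-3-homofarnesyloxiran-2-yl]ethyl}-1-methylcyclohex-2-en-1-yl]methyl 2,2-dimethylpropanoate
Conditions: Ti(OiPr)4 (15 mol %), L-(+)-diethyl tartrate (18 mol %), t-BuOOH, 4 Å MS, CH2Cl2, −25 °C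
Reagents that add atoms: tert-butyl hydroperoxide, CC(C)(C)OO
Why: Katsuki–Sharpless asymmetric epoxidation of the only allylic alcohol; the L-(+)-tartrate catalyst delivers oxygen to the face that gives C-10 R and C-11 S, and the Z alkene geometry becomes the cis relationship of C-9 and C-26 on the oxirane.

Step 11
Reactants: 18 epoxy diol
Product: 22 (2Z)-2-[(2S,3R,4R)-4-hydroxy-3-(hydroxymethyl)-4-methyl-2-(3-oxopropyl)-3-homofarnesylcyclohexylidene]propyl 2,2-dimethylpropanoate, via bis(trimethylsilyl) ether 19 (not isolated), via bicyclic C-7 carbocation 20 (not isolated), via silylated seco-aldehyde 21 (not isolated)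
Conditions: N,O-bis(trimethylsilyl)acetamide (3 equiv), CH2Cl2, 40 °C, evaporate; MeAlCl2 (2.5 equiv), CH2Cl2, −78 °C, 15 min; Et3N–MeOH quench; then aq. citric acid, THF, 0 °C
Reagents that add atoms: none
Why: Proposed new method: after in situ silylation, MeAlCl2 activates the oxirane and the ring A alkene attacks C-11 from the backside through a chair-like six-membered transition state (oxirane-initiated Stork–Eschenmoser cation–olefin cyclisation; inversion at C-11, oxygen kept on C-10, H-6 axial and trans to the axial C-26 arm, which sets C-6 as S), and the resulting tertiary C-7 cation then cleaves the flanking C-2–C-3 bond under the push of the C-3 silyloxy group (Grob fragmentation, formally a retro-Prins step) to release the aldehyde and the tetrasubstituted C-7=C-2 alkene, the axial CH2OPiv group on C-2 (syn to H-6 in the trans-fused cation) ending cis to C-6, that is Z; the closest known reactions are MeAlCl2-promoted epoxy-polyene cyclisations and the fragmentation of γ-hydroxy carbocations, and the same cyclisation–fragmentation logic is the accepted enzymatic origin of ring-A-seco triterpene aldehydes from oxidosqualene.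

Step 12
Reactants: 22 seco-aldehyde pivalate
Product: 23 (2Z)-2-[(2S,3R,4R)-4-hydroxy-3-(hydroxymethyl)-2-(3-hydroxypropyl)-4-methyl-3-homofarnesylcyclohexylidene]propan-1-ol
Conditions: iBu2AlH (7 equiv), CH2Cl2, −78 → 0 °C; aq. potassium sodium tartrate
Reagents that add atoms: none
Why: Hydride reduction with iBu2AlH converts the saturated aldehyde to the primary alcohol and cleaves the pivalate in the same operation; no stereocentre or alkene is affected.

Step 13
Reactants: 23 tetraol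
Product: 24 (2Z)-2-[(2S,3R,4R)-4-hydroxy-3-(hydroxymethyl)-2-(3-hydroxypropyl)-4-methyl-3-homofarnesylcyclohexylidene]propanal (target)
Conditions: activated MnO2 (20 equiv), CH2Cl2, 23 °C
Reagents that add atoms: none
Why: Chemoselective MnO2 oxidation of the single allylic primary alcohol to the conjugated aldehyde; the two saturated primary alcohols and the tertiary alcohol do not react, and the Z geometry fixed in step 11 is not disturbed under these neutral heterogeneous conditions.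

## Compound list

1 | 2-methylcyclohexane-1,3-dione | CC1C(=O)CCCC1=O | starting material
2 | 2-(hydroxymethyl)-2-methylcyclohexane-1,3-dione | CC1(CO)C(=O)CCCC1=O | intermediate
3 | (1-methyl-2,6-dioxocyclohexyl)methyl 2,2-dimethylpropanoate | CC(C)(C)C(=O)OCC1(C)C(=O)CCCC1=O | intermediate
4 | [(1S,2S)-2-hydroxy-1-methyl-6-oxocyclohexyl]methyl 2,2-dimethylpropanoate | O=C1CCC[C@H](O)[C@]1(C)COC(=O)C(C)(C)C | intermediate
5 | [(1S,2S)-1-methyl-6-oxo-2-(trimethylsilyloxy)cyclohexyl]methyl 2,2-dimethylpropanoate | O=C1CCC[C@H](O[Si](C)(C)C)[C@]1(C)COC(=O)C(C)(C)C | intermediate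
6 | [(1S,6S)-1-methyl-2-(trifluoromethylsulfonyloxy)-6-(trimethylsilyloxy)cyclohex-2-en-1-yl]methyl 2,2-dimethylpropanoate | O=S(=O)(OC1=CCC[C@H](O[Si](C)(C)C)[C@]1(C)COC(=O)C(C)(C)C)C(F)(F)F | intermediate
7 | (2E,6E)-1-bromo-3,7,11-trimethyldodeca-2,6,10-triene | CC(C)=CCC/C(C)=C/CC/C(C)=C/CBr | starting material
8 | dimethyl(propan-2-yloxy)[(3E,7E)-4,8,12-trimethyltrideca-3,7,11-trien-1-yl]silane | CC(C)=CCC/C(C)=C/CC/C(C)=C/CC[Si](C)(C)OC(C)C | intermediate
9 | (3E,7E)-4,8,12-trimethyltrideca-3,7,11-trien-1-ol | CC(C)=CCC/C(C)=C/CC/C(C)=C/CCO | intermediate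
10 | (3E,7E)-1-bromo-4,8,12-trimethyltrideca-3,7,11-triene | CC(C)=CCC/C(C)=C/CC/C(C)=C/CCBr | intermediate
11 | but-2-yn-1-ol | CC#CCO | starting material
12 | bromo[(3E,7E)-4,8,12-trimethyltrideca-3,7,11-trien-1-yl]magnesium | CC(C)=CCC/C(C)=C/CC/C(C)=C/CC[Mg]Br | intermediate
13 | 3-methyl-4-[(3E,7E)-4,8,12-trimethyltrideca-3,7,11-trien-1-yl]-2,5-dihydro-1,2-oxamagnesole (cyclic Z-alkenylmagnesium alkoxide) | CC(C)=CCC/C(C)=C/CC/C(C)=C/CCC1=C(C)[Mg]OC1 | intermediate
14 | (2Z)-3-methyl-2-[(3E,7E)-4,8,12-trimethyltrideca-3,7,11-trien-1-yl]penta-2,4-dien-1-ol | CC(C)=CCC/C(C)=C/CC/C(C)=C/CC/C(CO)=C(\C)C=C | intermediate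
15 | 9-{(3Z,7E,11E)-4-[(9-borabicyclo[3.3.1]nonan-9-yloxy)methyl]-3,8,12,16-tetramethylheptadeca-3,7,11,15-tetraen-1-yl}-9-borabicyclo[3.3.1]nonane | CC(C)=CCC/C(C)=C/CC/C(C)=C/CC/C(COB1C2CCCC1CCC2)=C(\C)CCB1C2CCCC1CCC2 | intermediate
16 | [(1S,6S)-2-[(3Z,7E,11E)-4-(hydroxymethyl)-3,8,12,16-tetramethylheptadeca-3,7,11,15-tetraen-1-yl]-1-methyl-6-(trimethylsilyloxy)cyclohex-2-en-1-yl]methyl 2,2-dimethylpropanoate | CC(C)=CCC/C(C)=C/CC/C(C)=C/CC/C(CO)=C(\C)CCC1=CCC[C@H](O[Si](C)(C)C)[C@]1(C)COC(=O)C(C)(C)C | intermediate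
17 | [(1S,6S)-6-hydroxy-2-[(3Z,7E,11E)-4-(hydroxymethyl)-3,8,12,16-tetramethylheptadeca-3,7,11,15-tetraen-1-yl]-1-methylcyclohex-2-en-1-yl]methyl 2,2-dimethylpropanoate | CC(C)=CCC/C(C)=C/CC/C(C)=C/CC/C(CO)=C(\C)CCC1=CCC[C@H](O)[C@]1(C)COC(=O)C(C)(C)C | intermediate
18 | [(1S,6S)-6-hydroxy-2-{2-[(2R,3S)-3-(hydroxymethyl)-2-methyl-3-[(3E,7E)-4,8,12-trimethyltrideca-3,7,11-trien-1-yl]oxiran-2-yl]ethyl}-1-methylcyclohex-2-en-1-yl]methyl 2,2-dimethylpropanoate | CC(C)=CCC/C(C)=C/CC/C(C)=C/CC[C@@]1(CO)O[C@]1(C)CCC2=CCC[C@H](O)[C@]2(C)COC(=O)C(C)(C)C | intermediate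
19 | bis(trimethylsilyl) ether of 18 (silyl on the C-26 and C-3 oxygens; same configurations) | CC(C)=CCC/C(C)=C/CC/C(C)=C/CC[C@@]1(CO[Si](C)(C)C)O[C@]1(C)CCC2=CCC[C@H](O[Si](C)(C)C)[C@]2(C)COC(=O)C(C)(C)C | intermediate
20 | trans-fused bicyclic C-7 carbocation (ring B closed, C-10 oxygen as methyldichloroaluminate, ring A intact with C-3 OTMS and axial CH2OPiv on C-2) | CC(C)=CCC/C(C)=C/CC/C(C)=C/CC[C@]1(CO[Si](C)(C)C)[C@H]2CC[C@H](O[Si](C)(C)C)[C@](C)(COC(=O)C(C)(C)C)[C+]2CC[C@@]1(C)O[Al-](C)(Cl)Cl | intermediate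
21 | C-10,C-26-bis(trimethylsilyl) ether of 22 | CC(C)=CCC/C(C)=C/CC/C(C)=C/CC[C@]1(CO[Si](C)(C)C)[C@@H](CCC=O)/C(=C(/C)COC(=O)C(C)(C)C)CC[C@@]1(C)O[Si](C)(C)C | intermediate
22 | (2Z)-2-[(2S,3R,4R)-4-hydroxy-3-(hydroxymethyl)-4-methyl-2-(3-oxopropyl)-3-[(3E,7E)-4,8,12-trimethyltrideca-3,7,11-trien-1-yl]cyclohexylidene]propyl 2,2-dimethylpropanoate | CC(C)=CCC/C(C)=C/CC/C(C)=C/CC[C@]1(CO)[C@@H](CCC=O)/C(=C(/C)COC(=O)C(C)(C)C)CC[C@@]1(C)O | intermediate
23 | (2Z)-2-[(2S,3R,4R)-4-hydroxy-3-(hydroxymethyl)-2-(3-hydroxypropyl)-4-methyl-3-[(3E,7E)-4,8,12-trimethyltrideca-3,7,11-trien-1-yl]cyclohexylidene]propan-1-ol | CC(C)=CCC/C(C)=C/CC/C(C)=C/CC[C@]1(CO)[C@@H](CCCO)/C(=C(/C)CO)CC[C@@]1(C)O | intermediate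
24 | (2Z)-2-[(2S,3R,4R)-4-hydroxy-3-(hydroxymethyl)-2-(3-hydroxypropyl)-4-methyl-3-[(3E,7E)-4,8,12-trimethyltrideca-3,7,11-trien-1-yl]cyclohexylidene]propanal | CC(C)=CCC/C(C)=C/CC/C(C)=C/CC[C@]1(CO)[C@@H](CCCO)/C(=C(/C)C=O)CC[C@@]1(C)O | target

## Step count and risks

Total steps: 13. Longest linear sequence: 10 (steps 1–5, then 9–13); the side-chain branch is steps 6–8.

**Step 11 (cyclisation–fragmentation cascade).** The risks are oxirane opening at C-10 instead of C-11, capture or deprotonation of the C-7 cation instead of fragmentation, and Prins re-closure of the aldehyde onto the new alkene.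

The fallback sets out from 6 and comes back at 23; it replaces the carbinol electrofuge by a ketal so that the fragmentation ends in an ester and cannot revert.
- 6 is desilylated with aqueous citric acid to the hydroxy enol triflate F1.
- Dess–Martin periodinane oxidises it to the keto enol triflate F2.
- 1,2-Bis(trimethylsilyloxy)ethane with catalytic TMSOTf ketalises it to the dioxolane enol triflate F3.
- Coupling with 15 as in step 9 gives the dioxolane allylic alcohol F4.
- Epoxidation as in step 10 gives the dioxolane epoxy alcohol F5, which is silylated in situ to its trimethylsilyl ether F6.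
- MeAlCl2 at −95 °C then triggers the same cyclisation; the departing fragment is now a 1,3-dioxolan-2-ylium ion, hydrolysed on work-up to the 2-hydroxyethyl ester F7.
- iBu2AlH as in step 12 reduces both esters of F7 and gives 23.

**Step 8 (anti-carbomagnesiation of an internal alkynol with a valuable Grignard reagent, then coupling).** The fallback sets out from 7 and comes back at 14; the Z geometry is enforced by a ring instead of a chelate.
- The lithium enolate of 1-(tert-butyldimethylsilyloxy)propan-2-one (LiN(iPr)2, THF, −78 °C) is alkylated with 7 to the silyloxy ketone F8.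
- Bu4NF gives the hydroxy ketone F9.
- Esterification with 2-(diethoxyphosphoryl)propanoic acid (DCC, DMAP) gives the phosphonate ester F10.
- Intramolecular Horner–Wadsworth–Emmons olefination (LiCl, DBU) closes the butenolide F11, whose ring holds C-9 cis to C-26.
- iBu2AlH at −78 °C gives the lactol F12, and Wittig methylenation (Ph3P=CH2) of its open hydroxy-enal form gives 14.

**Step 3 (CBS desymmetrisation).** The diastereoselection between the methyl and CH2OPiv arms is the uncertain point. The fallback sets out from 3 and comes back at 4; it replaces catalyst control by kinetic resolution (maximum yield 50%).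
- 3 is reduced without a chiral catalyst (NaBH4, MeOH, −78 °C) and the cis diastereomer is separated; it is the racemate of 4 and its enantiomer, the (1R,2R)-hydroxy ketone F13.
- Lipase-catalysed acylation (Burkholderia cepacia lipase, vinyl acetate) converts the (R)-carbinol F13 to the (1R,2R)-acetate F14, and unreacted 4 is recovered.

Further compounds

F1 | step 11 | [(1S,6S)-6-hydroxy-1-methyl-2-(trifluoromethylsulfonyloxy)cyclohex-2-en-1-yl]methyl 2,2-dimethylpropanoate | O=S(=O)(OC1=CCC[C@H](O)[C@]1(C)COC(=O)C(C)(C)C)C(F)(F)F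
F2 | step 11 | [(1R)-1-methyl-2-oxo-6-(trifluoromethylsulfonyloxy)cyclohex-5-en-1-yl]methyl 2,2-dimethylpropanoate | O=S(=O)(OC1=CCCC(=O)[C@]1(C)COC(=O)C(C)(C)C)C(F)(F)F
F3 | step 11 | [(6R)-6-methyl-7-(trifluoromethylsulfonyloxy)-1,4-dioxaspiro[4.5]dec-7-en-6-yl]methyl 2,2-dimethylpropanoate | O=S(=O)(OC1=CCCC2(OCCO2)[C@]1(C)COC(=O)C(C)(C)C)C(F)(F)F
F4 | step 11 | {(6S)-7-[(3Z,7E,11E)-4-(hydroxymethyl)-3,8,12,16-tetramethylheptadeca-3,7,11,15-tetraen-1-yl]-6-methyl-1,4-dioxaspiro[4.5]dec-7-en-6-yl}methyl 2,2-dimethylpropanoate | CC(C)=CCC/C(C)=C/CC/C(C)=C/CC/C(CO)=C(\C)CCC1=CCCC2(OCCO2)[C@]1(C)COC(=O)C(C)(C)C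
F5 | step 11 | {(6S)-7-{2-[(2R,3S)-3-(hydroxymethyl)-2-methyl-3-[(3E,7E)-4,8,12-trimethyltrideca-3,7,11-trien-1-yl]oxiran-2-yl]ethyl}-6-methyl-1,4-dioxaspiro[4.5]dec-7-en-6-yl}methyl 2,2-dimethylpropanoate | CC(C)=CCC/C(C)=C/CC/C(C)=C/CC[C@@]1(CO)O[C@]1(C)CCC2=CCCC3(OCCO3)[C@]2(C)COC(=O)C(C)(C)C
F6 | step 11 | trimethylsilyl ether of F5 (silyl on the C-26 oxygen) | CC(C)=CCC/C(C)=C/CC/C(C)=C/CC[C@@]1(CO[Si](C)(C)C)O[C@]1(C)CCC2=CCCC3(OCCO3)[C@]2(C)COC(=O)C(C)(C)C
F7 | step 11 | 2-hydroxyethyl 3-{(1S,2R,3R)-3-hydroxy-2-(hydroxymethyl)-3-methyl-6-[(2Z)-1-(2,2-dimethylpropanoyloxy)propan-2-ylidene]-2-[(3E,7E)-4,8,12-trimethyltrideca-3,7,11-trien-1-yl]cyclohexyl}propanoate | CC(C)=CCC/C(C)=C/CC/C(C)=C/CC[C@]1(CO)[C@@H](CCC(=O)OCCO)/C(=C(/C)COC(=O)C(C)(C)C)CC[C@@]1(C)O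
F8 | step 8 | (5E,9E)-1-(tert-butyldimethylsilyloxy)-6,10,14-trimethylpentadeca-5,9,13-trien-2-one | CC(C)=CCC/C(C)=C/CC/C(C)=C/CCC(=O)CO[Si](C)(C)C(C)(C)C
F9 | step 8 | (5E,9E)-1-hydroxy-6,10,14-trimethylpentadeca-5,9,13-trien-2-one | CC(C)=CCC/C(C)=C/CC/C(C)=C/CCC(=O)CO
F10 | step 8 | (5E,9E)-6,10,14-trimethyl-2-oxopentadeca-5,9,13-trien-1-yl 2-(diethoxyphosphoryl)propanoate | CC(C)=CCC/C(C)=C/CC/C(C)=C/CCC(=O)COC(=O)C(C)P(=O)(OCC)OCC
F11 | step 8 | 3-methyl-4-[(3E,7E)-4,8,12-trimethyltrideca-3,7,11-trien-1-yl]furan-2(5H)-one | CC(C)=CCC/C(C)=C/CC/C(C)=C/CCC1=C(C)C(=O)OC1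
F12 | step 8 | 3-methyl-4-[(3E,7E)-4,8,12-trimethyltrideca-3,7,11-trien-1-yl]-2,5-dihydrofuran-2-ol (lactol, both anomers) | CC(C)=CCC/C(C)=C/CC/C(C)=C/CCC1=C(C)C(O)OC1
F13 | step 3 | [(1R,2R)-2-hydroxy-1-methyl-6-oxocyclohexyl]methyl 2,2-dimethylpropanoate | O=C1CCC[C@@H](O)[C@@]1(C)COC(=O)C(C)(C)C
F14 | step 3 | [(1R,2R)-2-acetoxy-1-methyl-6-oxocyclohexyl]methyl 2,2-dimethylpropanoate | O=C1CCC[C@@H](OC(C)=O)[C@@]1(C)COC(=O)C(C)(C)C
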